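The benzene ring is disconnected at C2–C3 and C4–C5. The feature exploited is the pair of hydroxyl groups on the adjacent ring carbons C3 and C4. These two carbons are delivered together by vinylene carbonate, a masked cis-enediol. C1 (already carrying the propanoate chain), C2, C5 and C6 come from a 2-substituted buta-1,3-diene. A single thermal [4+2] cycloaddition thus assembles the complete six-membered carbocycle with both oxygens installed and the residual alkene at C1=C6. Raising the two carbinols to ketones is then enough for the ring to enolise into the arene. The precursor is hexadecyl 4-methylidenehex-5-enoate, made from the corresponding terminal alkynoate by enyne metathesis with ethylene.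

Key step: step 3

Assumption: arene locants (C1 bears the chain, C3 and C4 bear oxygen) are used for the ring carbons throughout. The target is achiral, so the two chiral intermediates are carried as racemates and drawn as one enantiomer.

Step 1
Reactants: 1 pent-4-ynoic acid; 2 hexadecan-1-ol
Product: 3 hexadecyl pent-4-ynoate
Conditions: 1 (1.1 equiv), TsOH·H2O (5 mol %), toluene, reflux, Dean–Stark
Reagents that add atoms: none
Why: Fischer esterification driven by azeotropic removal of water; the terminal alkyne is inert to catalytic sulfonic acid, and the small excess of bicarbonate-extractable acid 1 ensures that no waxy alcohol 2 is left to separate.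

Step 2
Reactants: 3 hexadecyl pent-4-ynoate; 4 ethylene
Product: 5 hexadecyl 4-methylidenehex-5-enoate
Conditions: second-generation Grubbs catalyst RuCl2(=CHPh)(PCy3)(SIMes) (5 mol %), 4 (4 bar), CH2Cl2, rt; ethyl vinyl ether quench, silica plug, BHT added for storage
Reagents that add atoms: none
Why: Ethylene–alkyne cross-metathesis (enyne metathesis), in which the ruthenium methylidene adds to the terminal alkyne, the resulting vinylcarbene is turned over by ethylene to release the 2-substituted butadiene with all atoms of both partners retained, ethylene pressure holds back alkyne oligomerisation and makes secondary metathesis of the diene degenerate, and the remote ester is tolerated.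

Step 3
Reactants: 5 hexadecyl 4-methylidenehex-5-enoate; 6 vinylene carbonate (1,3-dioxol-2-one)
Product: 7 hexadecyl 3-[(3aR*,7aS*)-2-oxo-3a,4,7,7a-tetrahydro-1,3-benzodioxol-5-yl]propanoate (racemic; cis ring fusion)
Conditions: 6 (5 equiv, freshly distilled), BHT (5 mol %), o-xylene (ca. 2 mol/L in 5), sealed tube, Ar, 170 °C, 24 h; excess 6 distilled off
Reagents that add atoms: none
Why: The s-cis conformer of 5 and the C=C bond of 6 combine in a concerted, suprafacial–suprafacial thermal [4+2] cycloaddition (Diels–Alder reaction) that forms C2–C3 and C4–C5 in one event and shifts the remaining π bond to C1=C6. The closest known reaction type is the uncatalysed addition of vinylene carbonate to butadiene, isoprene and 2,3-dimethylbutadiene at 160–180 °C. The only ring closed is the six-membered carbocycle, formed by intermolecular [4+2] annulation onto the intact dioxolanone, which ends up fused to it. The two new stereocentres C3a and C7a must be cis because the Z geometry locked in the five-membered dienophile is transferred suprafacially; neither partner is chiral, so the adduct is racemic, and both centres disappear on aromatisation. Regiochemistry does not arise because the dienophile is symmetric, and endo and exo approach lead to the same compound because the diene termini are unsubstituted. The selectivity actually needed is cross-addition over dimerisation or radical polymerisation of either alkene, secured by the fivefold excess of 6, high concentration, exclusion of oxygen and BHT, while the 2-alkyl group raises the s-cis population and the saturated ester is thermally inert.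

Step 4
Reactants: 7 hexadecyl 3-[(3aR*,7aS*)-2-oxo-3a,4,7,7a-tetrahydro-1,3-benzodioxol-5-yl]propanoate
Product: 8 hexadecyl 3-[(4R*,5S*)-4,5-dihydroxycyclohex-1-en-1-yl]propanoate (racemic cis-diol)
Conditions: LiOH·H2O (1.1 equiv), THF/H2O 4:1, 0 °C, 30 min; aq NH4Cl
Reagents that add atoms: none
Why: Alkaline hydrolysis (BAc2) of a cyclic carbonate protecting group, in which hydroxide should attack the strained, unhindered dioxolanone carbonyl faster than the unstrained ester of a long lipophilic alcohol, the near-stoichiometric base ends as hydrogencarbonate so the medium is self-limiting, no alcohol solvent is present that could transesterify, and only acyl–oxygen bonds break so the cis relationship of the two carbinol centres is retained.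

Step 5
Reactants: 8 hexadecyl 3-[(4R*,5S*)-4,5-dihydroxycyclohex-1-en-1-yl]propanoate
Product: 10 hexadecyl 3-(3,4-dihydroxyphenyl)propanoate, via cyclohex-4-ene-1,2-dione 9 (not isolated)
Conditions: (COCl)2 (2.4 equiv), DMSO (5 equiv), CH2Cl2, −78 °C, then 8 in CH2Cl2/THF; Et3N (8 equiv), −78 → 0 °C, Ar; dilute aq HCl
Reagents that add atoms: none
Why: Swern oxidation of both secondary carbinols gives the β,γ-unsaturated 1,2-dione 9, whose two amine-promoted enolisations towards C2 and C5 complete the aromatic sextet, a known passage from cyclohex-4-ene-1,2-diols to catechols that removes both stereocentres and leaves the ester untouched.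

Compound list
1 | pent-4-ynoic acid | C#CCCC(=O)O | starting material
2 | hexadecan-1-ol | CCCCCCCCCCCCCCCCO | starting material
3 | hexadecyl pent-4-ynoate | CCCCCCCCCCCCCCCCOC(=O)CCC#C | intermediate
4 | ethylene | C=C | starting material
5 | hexadecyl 4-methylidenehex-5-enoate | CCCCCCCCCCCCCCCCOC(=O)CCC(=C)C=C | intermediate
6 | vinylene carbonate (1,3-dioxol-2-one) | O=C1OC=CO1 | starting material
7 | hexadecyl 3-[(3aR*,7aS*)-2-oxo-3a,4,7,7a-tetrahydro-1,3-benzodioxol-5-yl]propanoate (racemic; cis-fused; one enantiomer drawn) | CCCCCCCCCCCCCCCCOC(=O)CCC1=CC[C@@H]2OC(=O)O[C@@H]2C1 | intermediate
8 | hexadecyl 3-[(4R*,5S*)-4,5-dihydroxycyclohex-1-en-1-yl]propanoate (racemic cis-diol; one enantiomer drawn) | CCCCCCCCCCCCCCCCOC(=O)CCC1=CC[C@H](O)[C@H](O)C1 | intermediate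
9 | hexadecyl 3-(4,5-dioxocyclohex-1-en-1-yl)propanoate (not isolated) | CCCCCCCCCCCCCCCCOC(=O)CCC1=CCC(=O)C(=O)C1 | intermediate
10 | hexadecyl 3-(3,4-dihydroxyphenyl)propanoate | CCCCCCCCCCCCCCCCOC(=O)CCc1ccc(O)c(O)c1 | target

Total step count: 5.
Longest linear sequence: 5 steps (1 or 2 → 3 → 5 → 7 → 8 → 10).

Steps most likely to fail

1. Step 3.
   - **Risk:** The cross-cycloaddition is slow at any temperature the partners tolerate. Self-dimerisation and radical polymerisation of the diene, or thermal polymerisation of the dienophile, may therefore consume the material first.
   - **Fallback:** It sets out from 2 and comes back at 10. Ring construction is given up and the arene is bought. Commercial 3-(3,4-dihydroxyphenyl)propanoic acid (O=C(O)CCc1ccc(O)c(O)c1) is condensed with 2 under the Fischer conditions of step 1 (TsOH·H2O, toluene/1,4-dioxane, Dean–Stark). Phenolic hydroxyls are not acylated under acid-catalysed equilibrium conditions, so no protection is needed. No compound outside the list is made on this way (entry F0).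

2. Step 5.
   - **Risk:** Surplus activated sulfoxide may capture the newly formed catechol by methylthiomethylation. One activated carbinol may be eliminated with loss of an oxygen. The catecholate may oxidise in air during the basic phase. The waxy diol may precipitate at −78 °C.
   - **Fallback:** It sets out from 8 and comes back at 10. Over-oxidation is accepted instead of being avoided. IBX (3.5 equiv, DMSO/THF, rt) oxidises 1,2-diols to 1,2-diones without C–C cleavage and then takes the resulting catechol on. Everything therefore funnels to the ortho-quinone hexadecyl 3-(3,4-dioxocyclohexa-1,5-dien-1-yl)propanoate F1. Without isolation, aqueous Na2S2O4 is added and reduces the quinone to 10.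

3. Step 4.
   - **Risk:** The rate gap between carbonate and ester may be too small. Partial saponification of the hexadecyl ester would then accompany carbonate cleavage.
   - **Fallback:** It sets out from 7 and comes back at 8. Selectivity is no longer requested. Excess LiOH (4 equiv, THF/H2O, rt) removes carbonate and ester together, and acidification gives 3-[(4R*,5S*)-4,5-dihydroxycyclohex-1-en-1-yl]propanoic acid F2. The liberated alcohol is extracted from the basic phase beforehand. SN2 O-alkylation of the carboxylate with 1-bromohexadecane (KHCO3, DMF, 50 °C) then rebuilds the ester. It cannot touch the neutral secondary alcohols, and it delivers 8.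

Further compounds
F0 | step 3 | none | none
F1 | step 5 | hexadecyl 3-(3,4-dioxocyclohexa-1,5-dien-1-yl)propanoate | CCCCCCCCCCCCCCCCOC(=O)CCC1=CC(=O)C(=O)C=C1
F2 | step 4 | 3-[(4R*,5S*)-4,5-dihydroxycyclohex-1-en-1-yl]propanoic acid (racemic cis-diol) | OC(=O)CCC1=CC[C@H](O)[C@H](O)C1
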